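The target is divided at the C8–CH2 bond into a ring A acylphloroglucinol, used as its Mannich base, and 5,7-dihydroxy-2,2,6-trimethylchroman-4-one. Everything rests on assembling ring C of that chromanone by a formal [4+2] union of a salicylaldehyde-derived heterodiene (O1–C8a–C4a–C4) with isobutene (C2, C3). The feature exploited is that O1 sits on C8a, the only oxygen-bearing carbon of ring B para to the C6 methyl; in the precursor, 6-hydroxy-2,4-diisopropoxy-3-methylbenzaldehyde, the other two oxygens are etherified, so only this one can cyclise. One acid-catalysed operation with trimethyl orthoformate forms C3–C4 and O1–C2, closes ring C and delivers C4 as a methyl ether, later oxidised to the ketone.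

Key step: step 4

Remark on the chemistry: C4 of the chromane intermediates is a temporary stereocentre, formed racemic and removed on oxidation. The only stereocentre of the target is bought in with (R)-2-methylbutanoic acid. Isopropyl ethers mask the two spectator phenols because they tolerate C–H borylation and the acidic key step and are cleaved by BCl3 without touching the ketone.

Step 1
Reactants: 1 2-methylresorcinol
Product: 2 2,6-diisopropoxytoluene
Conditions: 2-bromopropane (3 equiv), K2CO3 (3 equiv), DMF, 70 °C
Reagents that add atoms: 2-bromopropane, CC(C)Br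
Why: Williamson ether synthesis on both phenoxides gives ethers that are inert to the borylation catalyst, to base and to the dilute or catalytic acid used later.

Step 2
Reactants: 2 2,6-diisopropoxytoluene
Product: 4 3,5-diisopropoxy-4-methylphenol, via aryl pinacol boronate 3 (not isolated)
Conditions: [Ir(OMe)(cod)]2 (1.5 mol %), 4,4'-di-tert-butyl-2,2'-bipyridine (3 mol %), B2pin2 (0.7 equiv), THF, 80 °C; then KHSO5 (as Oxone, 2KHSO5·KHSO4·K2SO4), acetone/H2O, rt
Reagents that add atoms: KHSO5 (potassium peroxymonosulfate), [K+].[O-]S(=O)(=O)OO
Why: Sterically governed aromatic C–H borylation with the [Ir(OMe)(cod)]2/bipyridine catalyst should occur only at the ring C–H that has no ortho substituent (para to the methyl group), and one-pot oxidation of the C–B bond (aryl shift from boron to oxygen) gives the phenol.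

Step 3
Reactants: 4 3,5-diisopropoxy-4-methylphenol
Product: 5 6-hydroxy-2,4-diisopropoxy-3-methylbenzaldehyde
Conditions: MgCl2 (2 equiv), Et3N (4 equiv), (CH2O)n (6 equiv), MeCN, reflux; 1 M HCl work-up
Reagents that add atoms: paraformaldehyde (as formaldehyde), C=O
Why: Magnesium-mediated ortho-formylation of a phenol (Casnati–Skattebøl reaction), in which the ArOMgCl phenoxide delivers formaldehyde to the ortho carbon and a second formaldehyde oxidises the benzylic alkoxide by hydride transfer; the two ortho positions of 4 are equivalent and the para position is blocked, so a single salicylaldehyde should result.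

Step 4
Reactants: 5 6-hydroxy-2,4-diisopropoxy-3-methylbenzaldehyde; 6 isobutene; 7 trimethyl orthoformate
Product: 10 5,7-diisopropoxy-4-methoxy-2,2,6-trimethylchromane (racemic at C4), via dimethyl acetal 8 (not isolated), via oxocarbenium triflate 9 (not isolated)
Conditions: HC(OMe)3 (3 equiv), isobutene (10 equiv, condensed), TfOH (10 mol %), CH2Cl2, −40 → 0 °C, sealed tube; Et3N quench
Reagents that add atoms: none
Why: Acid-catalysed exchange with 7 turns the aldehyde into acetal 8, which ionises to oxocarbenium ion 9, the O-protonated form of a 4-methoxy ortho-quinone methide; the unsubstituted terminus of isobutene bonds to the benzylic carbon (C3–C4) and the tertiary carbocation so formed is trapped by the adjacent phenolic oxygen (O1–C2). The closest known reaction type is the acid-promoted inverse-electron-demand hetero-Diels–Alder (formal [4+2]) reaction of ortho-quinone methides, including alkoxy-substituted ones generated from salicylaldehyde acetals, with 1,1-disubstituted alkenes to give 4-alkoxychromanes. Ring C closes as a six-membered ring in an asynchronous [4+2] mode, intermolecular C–C bond formation being followed by ring-closing C–O bond formation. The one new stereocentre, C4, has no controlling element and forms as a racemate, which is acceptable because step 6 converts C4 into the carbonyl carbon. The step needs Markovnikov regiochemistry of the alkene (dimethyl-substituted carbon on oxygen), secured by the preference for the tertiary cation, and closure on the oxygen para to the methyl group, secured because the other two ring oxygens are isopropyl ethers. Excess alkene, low temperature, the methanol released and an amine quench should limit re-ionisation of the electron-rich product at C4 and Friedel–Crafts tert-butylation at C8.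

Step 5
Reactants: 10 5,7-diisopropoxy-4-methoxy-2,2,6-trimethylchromane
Product: 11 5,7-diisopropoxy-2,2,6-trimethylchroman-4-ol (racemic)
Conditions: 0.5 M aq. HCl, THF, 0 °C → rt; NaHCO3 quench
Reagents that add atoms: water, O
Why: SN1 solvolysis of the benzylic methyl ether, in which the C4–OMe bond flanked by an aryl ring with three oxygen donors ionises in dilute acid and the large excess of water returns the cation as the alcohol, E1 loss to the 2H-chromene being reversible there, while the aryl isopropyl ethers and the ring C ether are inert to dilute acid.

Step 6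
Reactants: 11 5,7-diisopropoxy-2,2,6-trimethylchroman-4-ol
Product: 12 5,7-diisopropoxy-2,2,6-trimethylchroman-4-one
Conditions: Dess–Martin periodinane (1.3 equiv), pyridine, CH2Cl2, 0 °C → rt
Reagents that add atoms: none
Why: Dess–Martin oxidation of the secondary benzylic alcohol to the aryl ketone, buffered with pyridine so that the acid-labile carbinol is not ionised; the temporary C4 stereocentre disappears here.

Step 7
Reactants: 12 5,7-diisopropoxy-2,2,6-trimethylchroman-4-one
Product: 13 5,7-dihydroxy-2,2,6-trimethylchroman-4-one
Conditions: BCl3 (5 equiv), CH2Cl2, −78 → 0 °C; then MeOH/H2O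
Reagents that add atoms: none
Why: Lewis-acid dealkylation of aryl isopropyl ethers with BCl3 (O-coordination, loss of the secondary alkyl group as 2-chloropropane, hydrolysis of the aryl borate), fastest at O5 through chelation with the C4 carbonyl; the C2–O1 ether is a weakly basic vinylogous ester oxygen, so ring C should survive.

Step 8
Reactants: 14 (R)-2-methylbutanoic acid; 15 2-methylphloroglucinol
Product: 17 (R)-2-methyl-1-(2,4,6-trihydroxy-3-methylphenyl)butan-1-one, via acid chloride 16 (not isolated)
Conditions: (COCl)2, DMF (cat.), CH2Cl2, 0 °C → rt, concentrate; then 15, AlCl3 (3.5 equiv), PhNO2/CH2Cl2, 0 °C → rt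
Reagents that add atoms: none
Why: Friedel–Crafts C-acylation of the symmetrical, highly nucleophilic 2-methylphloroglucinol (its two free ring carbons are equivalent) with an acid chloride made without base, so that no ketene can form and, without heating, the (R) centre next to the carbonyl should be carried through unchanged.

Step 9
Reactants: 17 (R)-2-methyl-1-(2,4,6-trihydroxy-3-methylphenyl)butan-1-one
Product: 18 (R)-1-(2,6-dihydroxy-4-methoxy-3-methylphenyl)-2-methylbutan-1-one
Conditions: Me2SO4 (1.0 equiv), K2CO3 (1.0 equiv), acetone, 0 °C → rt
Reagents that add atoms: dimethyl sulfate, COS(=O)(=O)OC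
Why: Williamson-type O-methylation under stoichiometric control, in which the 4-OH para to the acyl group is the most acidic phenol while the 2- and 6-OH are held back by hydrogen bonding to the neighbouring ketone; the weak base should not enolise the ketone, so the stereocentre is retained.

Step 10
Reactants: 18 (R)-1-(2,6-dihydroxy-4-methoxy-3-methylphenyl)-2-methylbutan-1-one
Product: 19 (R)-1-{3-[(dimethylamino)methyl]-2,6-dihydroxy-4-methoxy-5-methylphenyl}-2-methylbutan-1-one
Conditions: 37% aq. HCHO (1.2 equiv), 40% aq. Me2NH (1.5 equiv), EtOH, 0 °C → rt
Reagents that add atoms: formaldehyde, C=O; dimethylamine, CNC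
Why: Phenolic Mannich reaction (aminomethylation), in which the single unsubstituted ring carbon C5, ortho and para to free hydroxyls, is the only aromatic site open to the iminium ion from formaldehyde and dimethylamine.

Step 11
Reactants: 19 (R)-1-{3-[(dimethylamino)methyl]-2,6-dihydroxy-4-methoxy-5-methylphenyl}-2-methylbutan-1-one; 13 5,7-dihydroxy-2,2,6-trimethylchroman-4-one
Product: 20 8-{[2,4-dihydroxy-6-methoxy-5-methyl-3-[(2R)-2-methylbutanoyl]phenyl]methyl}-5,7-dihydroxy-2,2,6-trimethylchroman-4-one
Conditions: 19 (1.2 equiv), PhMe/1,4-dioxane, 100 °C, N2 stream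
Reagents that add atoms: none
Why: Thermal retro-Mannich loss of dimethylamine from 19 gives the ring A ortho-quinone methide, which is captured in a Michael-type C-alkylation by C8 of 13, the only free aromatic carbon of the chromanone (ortho to the 7-OH, para to the 5-OH); no base is added, so the stereocentre next to the ketone should stay (R).

Compound list
1 | 2-methylresorcinol (2-methylbenzene-1,3-diol) | Cc1c(O)cccc1O | starting material
2 | 2,6-diisopropoxytoluene (2-methyl-1,3-di(propan-2-yloxy)benzene) | Cc1c(OC(C)C)cccc1OC(C)C | intermediate
3 | 2-(3,5-diisopropoxy-4-methylphenyl)-4,4,5,5-tetramethyl-1,3,2-dioxaborolane | Cc1c(OC(C)C)cc(cc1OC(C)C)B1OC(C)(C)C(C)(C)O1 | intermediate (not isolated)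
4 | 3,5-diisopropoxy-4-methylphenol | Cc1c(OC(C)C)cc(O)cc1OC(C)C | intermediate
5 | 6-hydroxy-2,4-diisopropoxy-3-methylbenzaldehyde | O=Cc1c(O)cc(OC(C)C)c(C)c1OC(C)C | intermediate
6 | isobutene (2-methylpropene) | CC(C)=C | starting material
7 | trimethyl orthoformate | COC(OC)OC | starting material
8 | 2-(dimethoxymethyl)-3,5-diisopropoxy-4-methylphenol | COC(OC)c1c(O)cc(OC(C)C)c(C)c1OC(C)C | intermediate (not isolated)
9 | [(6-hydroxy-2,4-diisopropoxy-3-methylphenyl)methylidene](methyl)oxonium triflate (O-protonated 4-methoxy ortho-quinone methide) | C[O+]=Cc1c(O)cc(OC(C)C)c(C)c1OC(C)C.[O-]S(=O)(=O)C(F)(F)F | intermediate (not isolated)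
10 | 5,7-diisopropoxy-4-methoxy-2,2,6-trimethylchromane (racemic at C4) | COC1CC(C)(C)Oc2cc(OC(C)C)c(C)c(OC(C)C)c12 | intermediate
11 | 5,7-diisopropoxy-2,2,6-trimethylchroman-4-ol (racemic at C4) | OC1CC(C)(C)Oc2cc(OC(C)C)c(C)c(OC(C)C)c12 | intermediate
12 | 5,7-diisopropoxy-2,2,6-trimethylchroman-4-one | O=C1CC(C)(C)Oc2cc(OC(C)C)c(C)c(OC(C)C)c12 | intermediate
13 | 5,7-dihydroxy-2,2,6-trimethylchroman-4-one | O=C1CC(C)(C)Oc2cc(O)c(C)c(O)c12 | intermediate
14 | (R)-2-methylbutanoic acid | CC[C@@H](C)C(=O)O | starting material
15 | 2-methylphloroglucinol (2-methylbenzene-1,3,5-triol) | Cc1c(O)cc(O)cc1O | starting material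
16 | (R)-2-methylbutanoyl chloride | CC[C@@H](C)C(=O)Cl | intermediate (not isolated)
17 | (R)-2-methyl-1-(2,4,6-trihydroxy-3-methylphenyl)butan-1-one | CC[C@@H](C)C(=O)c1c(O)cc(O)c(C)c1O | intermediate
18 | (R)-1-(2,6-dihydroxy-4-methoxy-3-methylphenyl)-2-methylbutan-1-one | CC[C@@H](C)C(=O)c1c(O)cc(OC)c(C)c1O | intermediate
19 | (R)-1-{3-[(dimethylamino)methyl]-2,6-dihydroxy-4-methoxy-5-methylphenyl}-2-methylbutan-1-one | CC[C@@H](C)C(=O)c1c(O)c(CN(C)C)c(OC)c(C)c1O | intermediate
20 | 8-{[2,4-dihydroxy-6-methoxy-5-methyl-3-[(2R)-2-methylbutanoyl]phenyl]methyl}-5,7-dihydroxy-2,2,6-trimethylchroman-4-one (CNP0303209.1) | CC[C@@H](C)C(=O)c1c(O)c(C)c(OC)c(Cc2c(O)c(C)c(O)c3c2OC(C)(C)CC3=O)c1O | target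

Total step count: 11. Longest linear sequence: 8 steps (steps 1–7, then step 11); the ring A branch (steps 8–10) joins at step 11.

Steps most likely to fail

Step 4. The oxocarbenium ion is stabilised by three oxygen donors and may add isobutene only slowly. The electron-rich product can ionise again at C4 under the acid and then eliminate to the 2H-chromene or oligomerise, and Friedel–Crafts tert-butylation at C8 is a further drain. The fallback sets out from phenol 4 and returns at chromanone 12, bypassing steps 3–6. Phenol 4 would be warmed with 3-methylbut-2-enoic acid in P2O5/MeSO3H (Eaton's reagent, about 50 °C). Friedel–Crafts acylation at either of the equivalent ortho carbons gives the open-chain enone 1-(6-hydroxy-2,4-diisopropoxy-3-methylphenyl)-3-methylbut-2-en-1-one F1, which closes in the same pot by oxa-Michael addition of the phenol to give 12. The symmetry of 4 and its blocked para position again allow only the 6-methyl skeleton, and an isopropyl group lost after the acylation is harmless because step 7 removes both.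

Step 11. Capture of the ortho-quinone methide at the hindered, acyl-deactivated C8 may be slow, so that the ortho-quinone methide re-adds amine or condenses with itself, and long heating in the presence of the liberated amine risks exchange of the methylene bridge towards symmetrical dimers. The fallback reverses the roles of the partners: it sets out from chromanone 13 and ketone 18 and returns at target 20. Chromanone 13 would be aminomethylated at C8 (aq. HCHO, aq. Me2NH, EtOH, rt) to give 8-[(dimethylamino)methyl]-5,7-dihydroxy-2,2,6-trimethylchroman-4-one F2. Heating F2 with 18 (PhMe/1,4-dioxane, 100 °C) would generate the chromanone ortho-quinone methide, which the free C5 of the ring A ketone captures to give 20.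

Step 9. Discrimination among three phenolic hydroxyls may be incomplete, with over-methylation at O2 or O6 or C-methylation at C5. The fallback sets out from acid chloride 16 and returns at 18. Acid chloride 16 would acylate purchased 1,3,5-trimethoxy-2-methylbenzene F3 (AlCl3, CH2Cl2, 0 °C; the two free ring positions are equivalent) to give (R)-2-methyl-1-(2,4,6-trimethoxy-3-methylphenyl)butan-1-one F4. Excess BCl3 (CH2Cl2, 0 °C → rt) would then cleave only the two methoxy groups ortho to the ketone by chelation-directed demethylation and leave the para methoxy group, giving 18.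

Further compounds
F1 | step 4 | 1-(6-hydroxy-2,4-diisopropoxy-3-methylphenyl)-3-methylbut-2-en-1-one | CC(C)=CC(=O)c1c(O)cc(OC(C)C)c(C)c1OC(C)C
F2 | step 11 | 8-[(dimethylamino)methyl]-5,7-dihydroxy-2,2,6-trimethylchroman-4-one | CN(C)Cc1c(O)c(C)c(O)c2c1OC(C)(C)CC2=O
F3 | step 9 | 1,3,5-trimethoxy-2-methylbenzene (purchased) | COc1cc(OC)c(C)c(OC)c1
F4 | step 9 | (R)-2-methyl-1-(2,4,6-trimethoxy-3-methylphenyl)butan-1-one | CC[C@@H](C)C(=O)c1c(OC)cc(OC)c(C)c1OC
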